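**Retrosynthetic overview**

1. The route rests on ring B: its quaternary C1' is bonded directly to the alkylidene carbon C6', which also carries the C5' stereocentre. The C1'–C6' bond is made by adding a tertiary C1' radical to C6' of a C6'≡C7'–C8' ynoate, which closes ring B, the only ring formed (ring A arrives with retinal).
2. The ynoate comes from (S)-citronellal, whose C3 becomes C5': one-carbon degradation through the enamine, Corey–Fuchs olefination, carboxylation of the acetylide.
3. C15–C15' is cut by a Stille coupling between a ring-B polyenyl stannane (C15'–Sn) and the retro enol triflate (C15–OTf) made from all-trans-retinal by removal of H-4.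
4. The stannane is assembled by a Horner–Wadsworth–Emmons reaction of the C10' dienal with a C11'–C15' stannyl dienyl phosphonate. The dienal follows from the cyclised C8' enoate by thiyl-radical equilibration of C6'=C7', reduction, oxidation and one Wittig extension.
5. Iodine equilibration of the coupled polyene gives the all-E target.

Key step: step 5

Assumption: at C6'=C7' the arrangement with C8' syn to C5' is taken to be the thermodynamically preferred one (the C5' methine can turn its hydrogen into the alkene plane, the quaternary C1' cannot), so that the thiyl-radical and iodine equilibrations converge on the target geometry.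

**Route**

Step 1
Reactants: 1 (S)-citronellal
Product: 2 4-[(1E,3S)-3,7-dimethylocta-1,6-dien-1-yl]morpholine
Conditions: morpholine (2 equiv), K2CO3, 0 °C → rt; distillation
Reagents that add atoms: morpholine, C1COCCN1
Why: Enamine condensation of an unhindered aldehyde with a secondary amine should give the (E)-enamine; the C3 stereocentre is only allylic to the new C=C and is not touched.

Step 2
Reactants: 2 4-[(1E,3S)-3,7-dimethylocta-1,6-dien-1-yl]morpholine
Product: 3 (2S)-2,6-dimethylhept-5-enal
Conditions: CuCl (10 mol %), O2 (1 atm), MeCN, 0 °C → rt; crude aldehyde kept cold and used at once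
Reagents that add atoms: dioxygen, O=O
Why: Copper-catalysed oxygenation of an enamine cleaves the electron-rich N–C=C bond to the nor-aldehyde and the formamide, while the unactivated trisubstituted alkene should be inert and the neutral medium should preserve the now α-positioned stereocentre.

Step 3
Reactants: 3 (2S)-2,6-dimethylhept-5-enal
Product: 4 (3S)-1,1-dibromo-3,7-dimethylocta-1,6-diene
Conditions: Zn, PPh3, CBr4, CH2Cl2, rt, 24 h; then 3, rt
Reagents that add atoms: carbon tetrabromide, BrC(Br)(Br)Br
Why: Corey–Fuchs dibromo-olefination with the preformed ylide (zinc variant) is a non-basic Wittig-type reaction, so the α-stereocentre of the aldehyde should not epimerise.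

Step 4
Reactants: 4 (3S)-1,1-dibromo-3,7-dimethylocta-1,6-diene; 5 ethyl chloroformate
Product: 7 ethyl (4S)-4,8-dimethylnon-7-en-2-ynoate, via lithium acetylide 6 (not isolated)
Conditions: n-BuLi (2.1 equiv), THF, −78 °C; then ClCO2Et, −78 → 0 °C
Reagents that add atoms: none
Why: Second stage of the Corey–Fuchs sequence (elimination and lithium–bromine exchange to the lithium acetylide) followed by C-acylation with the chloroformate; the propargylic C–H is not acidic enough to be removed at −78 °C, so the stereocentre is kept.

Step 5
Reactants: 7 ethyl (4S)-4,8-dimethylnon-7-en-2-ynoate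
Product: 8 ethyl 2-[(6S)-2,2,6-trimethylcyclohexylidene]acetate as the mixture of its two C6'=C7' isomers
Conditions: Fe(acac)3 (30 mol %), PhSiH3 (2.5 equiv), EtOH (0.02 M), 60 °C, Ar
Reagents that add atoms: none
Why: The trivalent iron hydride formed from Fe(acac)3 and PhSiH3 in ethanol transfers a hydrogen atom to C2' of the trisubstituted alkene (Markovnikov sense) and leaves the tertiary C1' radical, which adds to the β-carbon C6' of the ynoate; the resulting C7' vinyl radical is reduced by divalent iron and protonated by ethanol (or takes a hydrogen atom directly) to give the enoate. The closest known reaction type is the iron-hydride reductive coupling of an unactivated alkene with an electron-poor π-bond in its intramolecular Giese form, together with 6-exo-dig cyclisations of tertiary alkyl radicals onto alkynoates under tin or silane mediation. Ring B closes in the 6-exo-dig mode, favoured over 7-endo by polarity matching (nucleophilic radical, electrophilic β-carbon) and ring size. No stereocentre is created: C5' comes from citronellal and none of its bonds changes, and C1' is not stereogenic. The step needs hydrogen-atom transfer to the electron-rich alkene in preference to the alkyne, which the electron-poor character of the ynoate secures, and it needs ring closure to outrun both simple reduction of the radical and 1,5-hydrogen transfer from C5'–H, which the activated acceptor and high dilution favour. The C6'=C7' geometry is not controlled here, because quenching of the linear vinyl radical from the less hindered C5' side places the ester syn to C1'; the product is therefore taken on as the isomer mixture, in which the 2Z form may well predominate, and the geometry is set in step 6.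

Step 6
Reactants: 8 ethyl 2-[(6S)-2,2,6-trimethylcyclohexylidene]acetate (mixture of C6'=C7' isomers)
Product: 9 ethyl (2E)-2-[(6S)-2,2,6-trimethylcyclohexylidene]acetate (ester syn to C5')
Conditions: PhSH (20 mol %), AIBN (10 mol %), PhH, 80 °C, until the isomer ratio no longer changes; chromatography on AgNO3–SiO2, the 2Z fraction returned to the equilibration
Reagents that add atoms: none
Why: Thiyl-radical E/Z equilibration (reversible addition of PhS• at C7', rotation about C6'–C7' and β-scission) should enrich the isomer whose ester faces C5', where the C5' hydrogen can lie in the alkene plane, whereas in the 2Z isomer a methyl of C1' must eclipse the ester; arylthiyl radicals add reversibly much faster than they abstract the allylic C5'–H and no base is present, so the stereocentre should be kept.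

Step 7
Reactants: 9 ethyl (2E)-2-[(6S)-2,2,6-trimethylcyclohexylidene]acetate
Product: 10 (2E)-2-[(6S)-2,2,6-trimethylcyclohexylidene]ethan-1-ol
Conditions: i-Bu2AlH (2.2 equiv), CH2Cl2, −78 → 0 °C; aqueous potassium sodium tartrate work-up
Reagents that add atoms: none
Why: 1,2-Reduction of a conjugated ester with i-Bu2AlH gives the allylic alcohol without conjugate reduction and with retention of the alkene geometry.

Step 8
Reactants: 10 (2E)-2-[(6S)-2,2,6-trimethylcyclohexylidene]ethan-1-ol
Product: 11 (2E)-2-[(6S)-2,2,6-trimethylcyclohexylidene]acetaldehyde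
Conditions: MnO2 (excess), CH2Cl2, rt, dark
Reagents that add atoms: none
Why: Allylic oxidation with MnO2 is neutral and heterogeneous, so neither the C6'=C7' geometry nor the γ-stereocentre C5' (which would be lost through a dienol) should be disturbed.

Step 9
Reactants: 11 (2E)-2-[(6S)-2,2,6-trimethylcyclohexylidene]acetaldehyde; 12 2-(triphenylphosphoranylidene)propanal
Product: 13 (2E,4E)-2-methyl-4-[(6S)-2,2,6-trimethylcyclohexylidene]but-2-enal
Conditions: PhMe, 85 °C, dark
Reagents that add atoms: none
Why: Wittig reaction with a stabilised formyl ylide is E-selective for the new C8'=C9' bond and runs without base, and the α-methyl dienal formed is less electrophilic than 11, so a second homologation should not compete.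

Step 10
Reactants: 14 (2E)-3-methylpent-2-en-4-yn-1-ol
Product: 15 (3E)-5-bromo-3-methylpent-3-en-1-yne
Conditions: PBr3 (0.4 equiv), pyridine (cat.), Et2O, −10 °C
Reagents that add atoms: phosphorus tribromide, BrP(Br)Br
Why: SN2 bromination of a primary allylic alcohol with PBr3 should keep the E geometry of the trisubstituted alkene.

Step 11
Reactants: 15 (3E)-5-bromo-3-methylpent-3-en-1-yne
Product: 16 diethyl [(2E)-3-methylpent-2-en-4-yn-1-yl]phosphonate
Conditions: P(OEt)3, neat, 90 °C, EtBr distilled off
Reagents that add atoms: triethyl phosphite, CCOP(OCC)OCC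
Why: Michaelis–Arbuzov reaction of a primary allylic bromide occurs at the CH2 terminus and leaves the alkene and alkyne unchanged.

Step 12
Reactants: 16 diethyl [(2E)-3-methylpent-2-en-4-yn-1-yl]phosphonate
Product: 17 diethyl [(2E,4E)-3-methyl-5-(tributylstannyl)penta-2,4-dien-1-yl]phosphonate
Conditions: Bu3SnH, PdCl2(PPh3)2 (2 mol %), THF, 0 °C → rt
Reagents that add atoms: tributyltin hydride, CCCC[SnH](CCCC)CCCC
Why: Palladium-catalysed syn-hydrostannation of a terminal alkyne flanked by a branched alkene carbon should place tin at the terminal carbon and give the (E)-vinylstannane.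

Step 13
Reactants: 13 (2E,4E)-2-methyl-4-[(6S)-2,2,6-trimethylcyclohexylidene]but-2-enal; 17 diethyl [(2E,4E)-3-methyl-5-(tributylstannyl)penta-2,4-dien-1-yl]phosphonate
Product: 19 tributyl{(1E,3E,5E,7E)-3,7-dimethyl-9-[(6S)-2,2,6-trimethylcyclohexylidene]nona-1,3,5,7-tetraen-1-yl}stannane (C8' syn to C5'), via sodium phosphonate carbanion 18 (not isolated)
Conditions: NaN(SiMe3)2, THF–DMPU, −78 °C; then 13, −78 → 0 °C, dark
Reagents that add atoms: none
Why: Horner–Wadsworth–Emmons olefination with an allylic phosphonate anion forms C10'=C11' mainly E; the vinylstannane is inert to the amide base, and fast carbonyl addition at −78 °C should pre-empt deprotonation at the remote C5'.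

Step 14
Reactants: 20 all-trans-retinal
Product: 22 (1E,3E,5E,7E)-3,7-dimethyl-9-(2,6,6-trimethylcyclohex-2-en-1-ylidene)nona-1,3,5,7-tetraen-1-yl trifluoromethanesulfonate (retro enol triflate, C6=C7 geometry open), via potassium hexaenolate 21 (not isolated)
Conditions: KOt-Bu (1.3 equiv), THF, −78 °C, slow addition of 20, then −40 °C; PhNTf2, −78 → −20 °C; dark; filtered through basic Al2O3 and used at once
Reagents that add atoms: N-phenylbis(trifluoromethanesulfonimide), O=S(=O)(N(c1ccccc1)S(=O)(=O)C(F)(F)F)C(F)(F)F
Why: Vinylogous enolisation followed by O-sulfonylation: removal of H-4 gives the linear, fully conjugated hexaenolate (the thermodynamic anion, reached with tert-butanol as proton shuttle), and triflation on oxygen fixes the retro pattern C4=C5, C6=C7 … C14=C15–OTf, as in the base-induced formation of retro-ionones and retro-retinoates.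

Step 15
Reactants: 19 tributyl{(1E,3E,5E,7E)-3,7-dimethyl-9-[(6S)-2,2,6-trimethylcyclohexylidene]nona-1,3,5,7-tetraen-1-yl}stannane; 22 retro enol triflate
Product: 23 (5'S)-4,5'-retro-β,β-carotene as a mixture of C6=C7 isomers
Conditions: Pd2(dba)3 (5 mol %), AsPh3 (40 mol %), LiCl (3 equiv), THF–NMP, rt, dark, Ar
Reagents that add atoms: none
Why: Stille coupling of an alkenyl triflate with an alkenylstannane (zerovalent palladium, chloride-assisted) forms the C15–C15' bond with retention of geometry at both sp2 carbons under neutral conditions that both polyenes should tolerate.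

Step 16
Reactants: 23 (5'S)-4,5'-retro-β,β-carotene as a mixture of C6=C7 isomers
Product: 24 (5'S,6E,6'E)-all-E-4,5'-retro-β,β-carotene (target CNP0257724.1)
Conditions: I2 (2 mol %), hexane–PhH, diffuse daylight, rt, Ar; crystallisation or HPLC of the all-E isomer, mother liquor re-equilibrated
Reagents that add atoms: none
Why: Iodine-catalysed photo-equilibration of a polyene (reversible addition of iodine atoms) should funnel the geometric isomers, including the 6Z form expected from the twisted 6-s-cis retinal, to the all-E isomer; the sp3 stereocentre C5' is not involved.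

**Compound list**

1 | (S)-citronellal, (3S)-3,7-dimethyloct-6-enal | C[C@@H](CCC=C(C)C)CC=O | starting material
2 | 4-[(1E,3S)-3,7-dimethylocta-1,6-dien-1-yl]morpholine | C[C@@H](CCC=C(C)C)/C=C/N1CCOCC1 | intermediate
3 | (2S)-2,6-dimethylhept-5-enal | C[C@@H](CCC=C(C)C)C=O | intermediate
4 | (3S)-1,1-dibromo-3,7-dimethylocta-1,6-diene | C[C@@H](CCC=C(C)C)C=C(Br)Br | intermediate
5 | ethyl chloroformate | CCOC(=O)Cl | starting material
6 | [(3S)-3,7-dimethyloct-6-en-1-yn-1-yl]lithium (formed in the flask) | [Li]C#C[C@@H](C)CCC=C(C)C | intermediate
7 | ethyl (4S)-4,8-dimethylnon-7-en-2-ynoate | CCOC(=O)C#C[C@@H](C)CCC=C(C)C | intermediate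
8 | ethyl 2-[(6S)-2,2,6-trimethylcyclohexylidene]acetate, mixture of the C6'=C7' isomers (2E, ester syn to C5', and 2Z, ester syn to C1') | CCOC(=O)C=C1[C@@H](C)CCCC1(C)C | intermediate
9 | ethyl (2E)-2-[(6S)-2,2,6-trimethylcyclohexylidene]acetate (ester syn to C5') | CCOC(=O)/C=C1\[C@@H](C)CCCC1(C)C | intermediate
10 | (2E)-2-[(6S)-2,2,6-trimethylcyclohexylidene]ethan-1-ol | OC/C=C1\[C@@H](C)CCCC1(C)C | intermediate
11 | (2E)-2-[(6S)-2,2,6-trimethylcyclohexylidene]acetaldehyde | O=C/C=C1\[C@@H](C)CCCC1(C)C | intermediate
12 | 2-(triphenylphosphoranylidene)propanal | CC(C=O)=P(c1ccccc1)(c1ccccc1)c1ccccc1 | starting material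
13 | (2E,4E)-2-methyl-4-[(6S)-2,2,6-trimethylcyclohexylidene]but-2-enal | O=C/C(C)=C/C=C1\[C@@H](C)CCCC1(C)C | intermediate
14 | (2E)-3-methylpent-2-en-4-yn-1-ol | OC/C=C(C)/C#C | starting material
15 | (3E)-5-bromo-3-methylpent-3-en-1-yne | BrC/C=C(C)/C#C | intermediate
16 | diethyl [(2E)-3-methylpent-2-en-4-yn-1-yl]phosphonate | CCOP(=O)(OCC)C/C=C(C)/C#C | intermediate
17 | diethyl [(2E,4E)-3-methyl-5-(tributylstannyl)penta-2,4-dien-1-yl]phosphonate | CCOP(=O)(OCC)C/C=C(C)/C=C/[Sn](CCCC)(CCCC)CCCC | intermediate
18 | sodium salt of the α-carbanion of 17 (formed in the flask) | [Na+].CCOP(=O)(OCC)[CH-]/C=C(C)/C=C/[Sn](CCCC)(CCCC)CCCC | intermediate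
19 | tributyl{(1E,3E,5E,7E)-3,7-dimethyl-9-[(6S)-2,2,6-trimethylcyclohexylidene]nona-1,3,5,7-tetraen-1-yl}stannane (C8' syn to C5') | CCCC[Sn](CCCC)(CCCC)/C=C/C(C)=C/C=C/C(C)=C/C=C1\[C@@H](C)CCCC1(C)C | intermediate
20 | all-trans-retinal | O=C/C=C(C)/C=C/C=C(C)/C=C/C1=C(C)CCCC1(C)C | starting material
21 | potassium retro-hexaenolate of retinal, H-4 removed (formed in the flask) | CC1=CCCC(C)(C)C1=C/C=C(C)/C=C/C=C(C)/C=C/[O-].[K+] | intermediate
22 | (1E,3E,5E,7E)-3,7-dimethyl-9-(2,6,6-trimethylcyclohex-2-en-1-ylidene)nona-1,3,5,7-tetraen-1-yl trifluoromethanesulfonate (C6=C7 geometry open) | CC1=CCCC(C)(C)C1=C/C=C(C)/C=C/C=C(C)/C=C/OS(=O)(=O)C(F)(F)F | intermediate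
23 | (5'S)-4,5'-retro-β,β-carotene, mixture of C6=C7 isomers | CC1=CCCC(C)(C)C1=C/C=C(C)/C=C/C=C(C)/C=C/C=C/C(C)=C/C=C/C(C)=C/C=C1\[C@@H](C)CCCC1(C)C | intermediate
24 | (5'S,6E,6'E)-all-E-4,5'-retro-β,β-carotene | CC1=CCCC(C)(C)\C1=C/C=C(C)/C=C/C=C(C)/C=C/C=C/C(C)=C/C=C/C(C)=C/C=C1\[C@@H](C)CCCC1(C)C | target

**Count and risks**

Total step count: 16. Longest linear sequence: 12 steps (steps 1–9, 13, 15, 16).

Steps most likely to fail:

1. Step 14. Deprotonation at the C13 methyl group, which lies cis to the formyl group, may outpace removal of the remote H-4 and lead to the cross-conjugated 13-methylene dienol triflate. Aldol self-condensation of retinal and decomposition of the polyenyl triflate may also intervene. The fallback sets out from 19 and commercial retinyl acetate and returns at 23. Iododestannylation of 19 (I2, CH2Cl2, −78 °C) should give the vinyl iodide (1E,3E,5E,7E)-1-iodo-3,7-dimethyl-9-[(6S)-2,2,6-trimethylcyclohexylidene]nona-1,3,5,7-tetraene F1. The retro pattern of ring A is produced without any enolate by the acid-catalysed vinylogous elimination of acetic acid from retinyl acetate (TsOH cat., PhH, rt), which should give anhydroretinol F2 with a terminal C14=C15 vinyl group. A Heck reaction of F1 with this terminal alkene (Pd(OAc)2, K2CO3, n-Bu4NCl, DMF, 40 °C, dark) should join C15' to C15 and re-form C14=C15 by β-hydride elimination, giving 23 for step 16.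

2. Step 5. The tertiary radical may be reduced before it cyclises (plain hydrogenation of the alkene), may abstract the C5' hydrogen by a 1,5-shift, or the iron hydride may attack the ynoate; oligomerisation is possible if the solution is too concentrated. The fallback sets out from 7 and returns at 8. Markovnikov addition of HBr (HBr in AcOH, CH2Cl2, −20 °C) should give the tertiary bromide ethyl (4S)-8-bromo-4,8-dimethylnon-2-ynoate F3. Slow addition of Bu3SnH with AIBN in PhH at 80 °C should then generate the same C1' radical by bromine abstraction, close ring B by the same 6-exo-dig addition and deliver hydrogen to the vinyl radical, giving the isomer mixture 8 for step 6.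

3. Step 2. The α-branched aldehyde may be degraded further under copper and oxygen, the trisubstituted alkene may be oxidised, or the new α-stereocentre may epimerise. The fallback sets out from 1 and returns at 3. Proline-catalysed α-aminoxylation of 1 with nitrosobenzene, followed in the same flask by NaBH4, should give (3S)-3,7-dimethyl-2-[(phenylamino)oxy]oct-6-en-1-ol F4, whose C2 configuration is immaterial. N–O cleavage (Zn, AcOH) should give (3S)-3,7-dimethyloct-6-ene-1,2-diol F5, and glycol cleavage with NaIO4 in aqueous THF at pH 7 should give 3 without touching the alkene or C3.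

**Further compounds**

F1 | step 14 | (1E,3E,5E,7E)-1-iodo-3,7-dimethyl-9-[(6S)-2,2,6-trimethylcyclohexylidene]nona-1,3,5,7-tetraene | I/C=C/C(C)=C/C=C/C(C)=C/C=C1\[C@@H](C)CCCC1(C)C
F2 | step 14 | anhydroretinol, all-E | CC1=CCCC(C)(C)\C1=C/C=C(C)/C=C/C=C(C)/C=C
F3 | step 5 | ethyl (4S)-8-bromo-4,8-dimethylnon-2-ynoate | CCOC(=O)C#C[C@@H](C)CCCC(C)(C)Br
F4 | step 2 | (3S)-3,7-dimethyl-2-[(phenylamino)oxy]oct-6-en-1-ol, C2 epimers | C[C@@H](CCC=C(C)C)C(CO)ONc1ccccc1
F5 | step 2 | (3S)-3,7-dimethyloct-6-ene-1,2-diol, C2 epimers | C[C@@H](CCC=C(C)C)C(O)CO
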